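**Retrosynthetic overview**
1. Labdane numbering is used (ring A: C1–C5 and C10; ring B: C5–C10; side chain C11–C16; C17 on C8, C18/C19 on C4, C20 on C10). Target 23 comes from the bicyclic bis-silyl ether 19 by inversion at C2 (oxidation, then hydride delivery from the equatorial side) and acetylation.
2. 19 comes from the open-chain tetraene sulfone 18 in one radical cascade: hydrogen atom transfer to the terminal isopropenyl group, closure of ring A at C4–C5, closure of ring B at C9–C10, then loss of PhSO2 from C7. No ring exists before this step.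
3. Enabling feature: in ring B the C7=C8 double bond lies directly beside C9, so a phenylsulfonyl group on C7 of the open chain makes C9 a radical acceptor and then leaves from the C8 radical, fixing the alkene at C7=C8. The ring A oxygen at C2, 1,3 to C4 and C10, sits equatorial in the chair fold and sets the absolute sense of C5, C9 and C10.
4. 18 is joined at C6–C7 by alkylation of allylic sulfone 16 (C7–C9, C11–C17; from geraniol) with allylic bromide 11 (C1–C6, C10, C18–C20; from (R)-epichlorohydrin).

Key step: step 12

Remark: the target is read as the ent-labdane (2S,5R,9R,10R) whose 2-acetoxy group is axial on ring A and cis to C20; the SMILES strings define the absolute configuration of every compound.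

**Route**

Step 1
Reactants: 1 (R)-epichlorohydrin; 2 isopropenylmagnesium bromide
Product: 3 (R)-1-chloro-4-methylpent-4-en-2-ol
Conditions: CuI (10 mol %), THF, −40 → 0 °C; aqueous work-up
Reagents that add atoms: none
Why: CuI-catalysed Grignard opening of the epoxide (SN2) occurs at the unsubstituted terminus faster than chloride displacement, so the stereocentre of 1 is not touched and is carried into 3.

Step 2
Reactants: 3 (R)-1-chloro-4-methylpent-4-en-2-ol
Product: 4 (R)-2-(2-methylprop-2-en-1-yl)oxirane
Conditions: NaOH (powder), Et2O, 0 °C → rt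
Reagents that add atoms: none
Why: Intramolecular Williamson etherification of the chlorohydrin alkoxide closes the epoxide at the primary carbon and leaves the stereocentre unchanged.

Step 3
Reactants: 4 (R)-2-(2-methylprop-2-en-1-yl)oxirane; 5 lithium acetylide–ethylenediamine complex
Product: 6 (R)-6-methylhept-6-en-1-yn-4-ol
Conditions: DMSO, 0 °C → rt; aqueous work-up
Reagents that add atoms: none
Why: SN2 opening of the terminal epoxide by the acetylide at the CH2 carbon should give the homopropargylic alcohol with the carbinol configuration retained.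

Step 4
Reactants: 6 (R)-6-methylhept-6-en-1-yn-4-ol
Product: 7 (R)-tert-butyldimethyl[(6-methylhept-6-en-1-yn-4-yl)oxy]silane
Conditions: TBSCl, imidazole, DMF, rt
Reagents that add atoms: tert-butyldimethylsilyl chloride, CC(C)(C)[Si](C)(C)Cl
Why: Imidazole-promoted silylation of the secondary alcohol masks it for the organometallic steps and makes it the bulky equatorial control group of step 12.

Step 5
Reactants: 7 (R)-tert-butyldimethyl[(6-methylhept-6-en-1-yn-4-yl)oxy]silane
Product: 10 (R,E)-5-[(tert-butyldimethylsilyl)oxy]-3,7-dimethylocta-2,7-dien-1-ol, via alkenyldimethylalane 8 (not isolated), via lithium alkenylalanate 9 (not isolated)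
Conditions: Me3Al (2.5 equiv), Cp2ZrCl2 (25 mol %), CH2Cl2, 0 °C → rt; solvent change to THF/hexane, n-BuLi, −78 °C; (CH2O)n, −78 °C → rt; aqueous work-up
Reagents that add atoms: trimethylaluminium, C[Al](C)C; paraformaldehyde (as formaldehyde), C=O
Why: Negishi carboalumination adds methyl and aluminium syn across the terminal alkyne with aluminium at the terminus, and the alanate attacks formaldehyde with retention, so the syn addition sets the (E)-trisubstituted alkene while the 1,1-disubstituted alkene stays inert.

Step 6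
Reactants: 10 (R,E)-5-[(tert-butyldimethylsilyl)oxy]-3,7-dimethylocta-2,7-dien-1-ol
Product: 11 (R,E)-[(8-bromo-2,6-dimethylocta-1,6-dien-4-yl)oxy](tert-butyl)dimethylsilane
Conditions: CBr4, PPh3, CH2Cl2, −20 → 0 °C
Reagents that add atoms: tetrabromomethane, BrC(Br)(Br)Br
Why: The Appel reaction converts the primary allylic alcohol into the bromide by SN2 under neutral conditions that preserve the alkene geometry and the silyl ether.

Step 7
Reactants: 12 geraniol
Product: 13 tert-butyl{[(2E)-3,7-dimethylocta-2,6-dien-1-yl]oxy}dimethylsilane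
Conditions: TBSCl, imidazole, DMF, rt
Reagents that add atoms: tert-butyldimethylsilyl chloride, CC(C)(C)[Si](C)(C)Cl
Why: Standard silylation protects the primary allylic alcohol against the base of step 11.

Step 8
Reactants: 13 tert-butyl{[(2E)-3,7-dimethylocta-2,6-dien-1-yl]oxy}dimethylsilane
Product: 14 (2E,6E)-8-[(tert-butyldimethylsilyl)oxy]-2,6-dimethylocta-2,6-dien-1-ol
Conditions: SeO2 (30 mol %), t-BuOOH (3 equiv), salicylic acid (10 mol %), CH2Cl2, 0 °C → rt
Reagents that add atoms: tert-butyl hydroperoxide, CC(C)(C)OO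
Why: SeO2-catalysed allylic oxidation (ene reaction, then [2,3]-sigmatropic shift) should select the (E)-methyl group of the distal, more electron-rich alkene and give the (E)-allylic alcohol, the alkene next to the silyloxymethyl group being deactivated.

Step 9
Reactants: 14 (2E,6E)-8-[(tert-butyldimethylsilyl)oxy]-2,6-dimethylocta-2,6-dien-1-ol
Product: 15 {[(2E,6E)-8-bromo-3,7-dimethylocta-2,6-dien-1-yl]oxy}(tert-butyl)dimethylsilane
Conditions: CBr4, PPh3, CH2Cl2, −20 → 0 °C
Reagents that add atoms: tetrabromomethane, BrC(Br)(Br)Br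
Why: The Appel reaction gives the primary allylic bromide by SN2 without allylic transposition.

Step 10
Reactants: 15 {[(2E,6E)-8-bromo-3,7-dimethylocta-2,6-dien-1-yl]oxy}(tert-butyl)dimethylsilane
Product: 16 tert-butyl{[(2E,6E)-3,7-dimethyl-8-(phenylsulfonyl)octa-2,6-dien-1-yl]oxy}dimethylsilane
Conditions: PhSO2Na, DMF, rt
Reagents that add atoms: sodium benzenesulfinate, [Na+].[O-]S(=O)c1ccccc1
Why: S-alkylation of the sulfinate by the primary allylic bromide (SN2) should give the allylic sulfone with the (E)-geometry intact.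

Step 11
Reactants: 16 tert-butyl{[(2E,6E)-3,7-dimethyl-8-(phenylsulfonyl)octa-2,6-dien-1-yl]oxy}dimethylsilane; 11 (R,E)-[(8-bromo-2,6-dimethylocta-1,6-dien-4-yl)oxy](tert-butyl)dimethylsilane
Product: 18 (4R,6E,10E,14E)-4,16-bis[(tert-butyldimethylsilyl)oxy]-2,6,10,14-tetramethyl-9-(phenylsulfonyl)hexadeca-1,6,10,14-tetraene (both epimers at the sulfone carbon), via lithiated sulfone 17 (not isolated)
Conditions: n-BuLi, THF/DMPU, −78 °C; then 11, −78 → −20 °C
Reagents that add atoms: none
Why: Alkylation of the allylic sulfone carbanion by the allylic bromide takes place at the carbon alpha to sulfur (SN2) and joins C6 to C7 with both (E)-alkenes intact; the sulfone-bearing centre forms without control, which does not matter because step 12 erases it.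

Step 12
Reactants: 18 (4R,6E,10E,14E)-4,16-bis[(tert-butyldimethylsilyl)oxy]-2,6,10,14-tetramethyl-9-(phenylsulfonyl)hexadeca-1,6,10,14-tetraene
Product: 19 (2R,5R,9R,10R)-2,15-bis[(tert-butyldimethylsilyl)oxy]labda-7,13E-diene (C2–OSi equatorial and trans to C20)
Conditions: Fe(acac)3 (50 mol %), PhSiH3 (3 equiv, slow addition), EtOH/ethylene glycol 5:1, 0.01 M, 60 °C
Reagents that add atoms: none
Why: Proposed new method: the iron hydride formed from Fe(acac)3 and PhSiH3 should transfer a hydrogen atom to the terminal 1,1-disubstituted alkene to give the tertiary C4 radical, which adds to C5; the tertiary C10 radical so formed adds to C9 of the allylic sulfone, and the C8 radical expels the phenylsulfonyl radical from C7 by beta-scission, which divalent iron reduces to sulfinate with return of trivalent iron. The closest known reaction types are the Fe(acac)3/PhSiH3 hydrogen-atom-transfer radical polyene cyclization and the radical addition–fragmentation allylation with allyl sulfones; their union with an in-chain allylic sulfone as terminator is the untested part. Ring A closes 6-endo-trig (C4 onto C5) and ring B closes 6-endo-trig (C10 onto C9), 5-exo closure being disfavoured in both cases because the nearer alkene carbon (C10, then C8) is fully substituted. C5 and C10 are set trans by the chair–chair fold of the (E)-C5=C10 alkene, C9 by the (E)-C8=C9 geometry that places C11 equatorial, and the absolute sense of all three by the C2 silyloxy group, which takes the equatorial site of the ring A chair to avoid the methyl groups on C4 and C10. The step needs hydrogen atom transfer to the isopropenyl group in preference to three trisubstituted alkenes, which the low steric demand of the 1,1-disubstituted alkene should secure, and a defined alkene position, which the C7–S bond secures because only C7 can lose the leaving radical; both C7 epimers of 18 should converge on 19.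

Step 13
Reactants: 19 (2R,5R,9R,10R)-2,15-bis[(tert-butyldimethylsilyl)oxy]labda-7,13E-diene
Product: 20 (2R,5R,9R,10R)-labda-7,13E-diene-2,15-diol
Conditions: Bu4NF (3 equiv), THF, rt → 45 °C
Reagents that add atoms: none
Why: Fluoride-mediated desilylation cleaves both Si–O bonds without touching the alkenes or any stereocentre.

Step 14
Reactants: 20 (2R,5R,9R,10R)-labda-7,13E-diene-2,15-diol
Product: 21 (5R,9R,10R)-2-oxolabda-7,13E-dien-15-al
Conditions: Dess–Martin periodinane (3 equiv), pyridine, CH2Cl2, 0 °C → rt
Reagents that add atoms: none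
Why: Dess–Martin oxidation should convert the secondary carbinol into the C2 ketone and the allylic alcohol into the (E)-enal under buffered conditions, removing the control stereocentre once it has done its work.

Step 15
Reactants: 21 (5R,9R,10R)-2-oxolabda-7,13E-dien-15-al
Product: 22 (2S,5R,9R,10R)-labda-7,13E-diene-2,15-diol (2-OH axial and cis to C20)
Conditions: NaBH4, CeCl3·7H2O, MeOH, −40 → 0 °C
Reagents that add atoms: none
Why: Luche reduction should deliver hydride 1,2 to the enal and to the C2 ketone from the equatorial side, because the axial path is blocked by the syn-axial methyl groups on C4 and C10, so the axial (2S) alcohol is expected.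

Step 16
Reactants: 22 (2S,5R,9R,10R)-labda-7,13E-diene-2,15-diol
Product: 23 (2S,5R,9R,10R)-labda-7,13E-diene-2,15-diyl diacetate
Conditions: Ac2O, pyridine, DMAP (10 mol %), CH2Cl2, rt
Reagents that add atoms: acetic anhydride, CC(=O)OC(C)=O
Why: DMAP-catalysed acylation should esterify the primary allylic alcohol and the hindered axial secondary alcohol with retention at C2.

**Compound list**
1 | (R)-epichlorohydrin | ClC[C@H]1CO1 | starting material
2 | isopropenylmagnesium bromide | CC(=C)[Mg]Br | starting material
3 | (R)-1-chloro-4-methylpent-4-en-2-ol | C=C(C)C[C@@H](O)CCl | intermediate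
4 | (R)-2-(2-methylprop-2-en-1-yl)oxirane | C=C(C)C[C@@H]1CO1 | intermediate
5 | lithium acetylide–ethylenediamine complex | [Li]C#C.NCCN | starting material
6 | (R)-6-methylhept-6-en-1-yn-4-ol | C=C(C)C[C@@H](O)CC#C | intermediate
7 | (R)-tert-butyldimethyl[(6-methylhept-6-en-1-yn-4-yl)oxy]silane | C=C(C)C[C@@H](O[Si](C)(C)C(C)(C)C)CC#C | intermediate
8 | alkenyldimethylalane from 7 (E; not isolated) | C=C(C)C[C@@H](O[Si](C)(C)C(C)(C)C)C/C(C)=C/[Al](C)C | intermediate
9 | lithium butyl(alkenyl)dimethylalanate from 8 (not isolated) | C=C(C)C[C@@H](O[Si](C)(C)C(C)(C)C)C/C(C)=C/[Al-](C)(C)CCCC.[Li+] | intermediate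
10 | (R,E)-5-[(tert-butyldimethylsilyl)oxy]-3,7-dimethylocta-2,7-dien-1-ol | C=C(C)C[C@@H](O[Si](C)(C)C(C)(C)C)C/C(C)=C/CO | intermediate
11 | (R,E)-[(8-bromo-2,6-dimethylocta-1,6-dien-4-yl)oxy](tert-butyl)dimethylsilane | C=C(C)C[C@@H](O[Si](C)(C)C(C)(C)C)C/C(C)=C/CBr | intermediate
12 | geraniol | CC(C)=CCC/C(C)=C/CO | starting material
13 | tert-butyl{[(2E)-3,7-dimethylocta-2,6-dien-1-yl]oxy}dimethylsilane | CC(C)=CCC/C(C)=C/CO[Si](C)(C)C(C)(C)C | intermediate
14 | (2E,6E)-8-[(tert-butyldimethylsilyl)oxy]-2,6-dimethylocta-2,6-dien-1-ol | OC/C(C)=C/CC/C(C)=C/CO[Si](C)(C)C(C)(C)C | intermediate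
15 | {[(2E,6E)-8-bromo-3,7-dimethylocta-2,6-dien-1-yl]oxy}(tert-butyl)dimethylsilane | BrC/C(C)=C/CC/C(C)=C/CO[Si](C)(C)C(C)(C)C | intermediate
16 | tert-butyl{[(2E,6E)-3,7-dimethyl-8-(phenylsulfonyl)octa-2,6-dien-1-yl]oxy}dimethylsilane | O=S(=O)(C/C(C)=C/CC/C(C)=C/CO[Si](C)(C)C(C)(C)C)c1ccccc1 | intermediate
17 | alpha-lithiated sulfone from 16 (not isolated) | [Li]C(/C(C)=C/CC/C(C)=C/CO[Si](C)(C)C(C)(C)C)S(=O)(=O)c1ccccc1 | intermediate
18 | (4R,6E,10E,14E)-4,16-bis[(tert-butyldimethylsilyl)oxy]-2,6,10,14-tetramethyl-9-(phenylsulfonyl)hexadeca-1,6,10,14-tetraene, both epimers at the sulfone carbon | C=C(C)C[C@@H](O[Si](C)(C)C(C)(C)C)C/C(C)=C/CC(/C(C)=C/CC/C(C)=C/CO[Si](C)(C)C(C)(C)C)S(=O)(=O)c1ccccc1 | intermediate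
19 | (2R,5R,9R,10R)-2,15-bis[(tert-butyldimethylsilyl)oxy]labda-7,13E-diene | CC(C)(C)[Si](C)(C)OC/C=C(\C)CC[C@@H]1C(C)=CC[C@@H]2C(C)(C)C[C@@H](O[Si](C)(C)C(C)(C)C)C[C@@]12C | intermediate
20 | (2R,5R,9R,10R)-labda-7,13E-diene-2,15-diol | OC/C=C(\C)CC[C@@H]1C(C)=CC[C@@H]2C(C)(C)C[C@@H](O)C[C@@]12C | intermediate
21 | (5R,9R,10R)-2-oxolabda-7,13E-dien-15-al | O=C/C=C(\C)CC[C@@H]1C(C)=CC[C@@H]2C(C)(C)CC(=O)C[C@@]12C | intermediate
22 | (2S,5R,9R,10R)-labda-7,13E-diene-2,15-diol | OC/C=C(\C)CC[C@@H]1C(C)=CC[C@@H]2C(C)(C)C[C@H](O)C[C@@]12C | intermediate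
23 | (2S,5R,9R,10R)-labda-7,13E-diene-2,15-diyl diacetate | CC(=O)OC/C=C(\C)CC[C@@H]1C(C)=CC[C@@H]2C(C)(C)C[C@H](OC(C)=O)C[C@@]12C | target

**Step count and risks**
Total step count: 16. Longest linear sequence: 12 steps (steps 1–6, then 11–16).

Steps most likely to fail:

1. Step 12 (Proposed new method). Hydrogen atom transfer may go to a trisubstituted alkene instead of the isopropenyl group. The C4 or C10 radical may be reduced before it cyclizes. Beta-scission may be slow for the C7 epimer whose C–S bond cannot align with the C8 radical, so that the chain ends at a saturated sulfone. The fallback uses known chemistry, sets out from 18 and returns at 19. Deprotonation alpha to sulfur (LiN(i-Pr)2, THF, −78 °C) and oxidation of the carbanion with bis(trimethylsilyl) peroxide should give the C7 ketone, (4R,6E,10E,14E)-4,16-bis[(tert-butyldimethylsilyl)oxy]-2,6,10,14-tetramethylhexadeca-1,6,10,14-tetraen-9-one F1. The known Fe(acac)3/PhSiH3 hydrogen-atom-transfer radical bicyclization, ended by Giese addition to this enone, should give the trans-fused 2,15-bis(silyloxy)labd-13E-en-7-one F2. Enol triflation on the more substituted side (Tf2O, 2,6-di-tert-butyl-4-methylpyridine) should give the C7 enol triflate F3, and reduction with Pd(OAc)2, PPh3, Bu3N and HCO2H would then give 19.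

2. Step 15. Hydride delivery to C2 may be less face-selective than expected with the small borohydride, and the enal may undergo conjugate reduction or E/Z isomerization. The fallback sets out from 20 and returns at 23. Selective acetylation of the primary allylic alcohol (vinyl acetate with an immobilised lipase, or AcCl/2,4,6-collidine at −78 °C) should give (2R,5R,9R,10R)-2-hydroxylabda-7,13E-dien-15-yl acetate F4. Dess–Martin oxidation should give (5R,9R,10R)-2-oxolabda-7,13E-dien-15-yl acetate F5. The bulky LiBH(s-Bu)3 (THF, −78 °C), which can approach only from the equatorial side, should give the axial alcohol (2S,5R,9R,10R)-2-hydroxylabda-7,13E-dien-15-yl acetate F6, and acetylation (Ac2O, DMAP) would give 23.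

3. Step 5. Carbometalation may stall or lose regioselectivity because the silyl ether binds the aluminium reagent, or the alkenyl group may transfer poorly to formaldehyde. The fallback sets out from 7 and returns at 10. Deprotonation with n-BuLi and addition to (CH2O)n should give the propargylic alcohol (R)-5-[(tert-butyldimethylsilyl)oxy]-7-methyloct-7-en-2-yn-1-ol F7. Hydroxyl-directed trans-hydroalumination with NaAlH2(OCH2CH2OCH3)2 and iodinolysis should give (R,Z)-5-[(tert-butyldimethylsilyl)oxy]-3-iodo-7-methylocta-2,7-dien-1-ol F8. Substitution of iodide by Me2CuLi with retention of alkene geometry would give 10.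

**Further compounds**
F1 | step 12 | (4R,6E,10E,14E)-4,16-bis[(tert-butyldimethylsilyl)oxy]-2,6,10,14-tetramethylhexadeca-1,6,10,14-tetraen-9-one | C=C(C)C[C@@H](O[Si](C)(C)C(C)(C)C)C/C(C)=C/CC(=O)/C(C)=C/CC/C(C)=C/CO[Si](C)(C)C(C)(C)C
F2 | step 12 | 2,15-bis[(tert-butyldimethylsilyl)oxy]labd-13E-en-7-one, ring stereocentres C2, C5, C9 and C10 as in 19, C8 epimers | CC(C)(C)[Si](C)(C)OC/C=C(\C)CC[C@@H]1C(C)C(=O)C[C@@H]2C(C)(C)C[C@@H](O[Si](C)(C)C(C)(C)C)C[C@@]12C
F3 | step 12 | 2,15-bis[(tert-butyldimethylsilyl)oxy]labda-7,13E-dien-7-yl trifluoromethanesulfonate, ring stereocentres as in 19 | CC(C)(C)[Si](C)(C)OC/C=C(\C)CC[C@@H]1C(C)=C(OS(=O)(=O)C(F)(F)F)C[C@@H]2C(C)(C)C[C@@H](O[Si](C)(C)C(C)(C)C)C[C@@]12C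
F4 | step 15 | (2R,5R,9R,10R)-2-hydroxylabda-7,13E-dien-15-yl acetate | CC(=O)OC/C=C(\C)CC[C@@H]1C(C)=CC[C@@H]2C(C)(C)C[C@@H](O)C[C@@]12C
F5 | step 15 | (5R,9R,10R)-2-oxolabda-7,13E-dien-15-yl acetate | CC(=O)OC/C=C(\C)CC[C@@H]1C(C)=CC[C@@H]2C(C)(C)CC(=O)C[C@@]12C
F6 | step 15 | (2S,5R,9R,10R)-2-hydroxylabda-7,13E-dien-15-yl acetate | CC(=O)OC/C=C(\C)CC[C@@H]1C(C)=CC[C@@H]2C(C)(C)C[C@H](O)C[C@@]12C
F7 | step 5 | (R)-5-[(tert-butyldimethylsilyl)oxy]-7-methyloct-7-en-2-yn-1-ol | C=C(C)C[C@@H](O[Si](C)(C)C(C)(C)C)CC#CCO
F8 | step 5 | (R,Z)-5-[(tert-butyldimethylsilyl)oxy]-3-iodo-7-methylocta-2,7-dien-1-ol | C=C(C)C[C@@H](O[Si](C)(C)C(C)(C)C)C/C(I)=C/CO
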